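**Retrosynthetic overview**

1. Target 23 ⇒ 3-methoxy-1,2-dioxane 19 + ketene acetal 21: the C3–CH2CO2H bond is made last by peroxycarbenium alkylation.
2. 19 ⇒ 3,6-dimethoxy-1,2-dioxane 18: the C6–CH3 bond is made by a new axial C-methylation of the tertiary peroxycarbenium ion.
3. 18 ⇒ cyclobutanol 15: O2 is inserted into the C1–C2 bond by aerobic oxidative ring expansion (4 → 6). This is the only ring-forming event; the cyclobutane is bought.
4. 15 ⇒ α-siloxycyclobutanone 13 (desymmetrised 3-methylcyclobutanone, carries C4) + side-chain iodide 9 (organolithium addition).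
5. 9 ⇒ PhMgBr + 6-bromohex-1-ene + butenylMgBr; both methyl stereocentres come from two Zr-catalysed carboaluminations.

Assumptions: dioxane ring atoms are numbered as in the target (O1, O2, C3–C6) in all names; the (R,R)-lithium amide is taken to give the (S)-enol ether 11 (if the sense proves opposite, the (S,S)-amide is used); the (+)-ZACA catalyst is taken to give the (S)- and the (−)-catalyst the (R)-2-methylalkyl-alane.

**Route**

Step 1
Reactants: 1 phenylmagnesium bromide; 2 6-bromohex-1-ene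
Product: 3 hex-5-en-1-ylbenzene
Conditions: Li2CuCl4 (3 mol%), THF/NMP, 0 → 23 °C
Reagents that add atoms: none
Why: Copper-catalysed (Kochi-type) Grignard/primary alkyl bromide cross-coupling proceeds by SN2-like substitution without touching the terminal alkene; no stereocentre is formed.

Step 2
Reactants: 3 hex-5-en-1-ylbenzene
Product: 5 [(5S)-6-iodo-5-methylhexyl]benzene, via alkylalane 4 (not isolated)
Conditions: Me3Al (2 equiv), (+)-(NMI)2ZrCl2 (3 mol%), MAO (cat.), CH2Cl2, 0 °C; evaporate; I2 (3.5 equiv), THF, 0 °C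
Reagents that add atoms: trimethylaluminium C[Al](C)C; iodine II
Why: Zr-catalysed asymmetric carboalumination (ZACA) adds Me–Al across the terminal alkene with catalyst-controlled face selectivity, setting C5 as (S) (typically 80–90% ee), and iodinolysis of the primary C–Al bond does not touch that centre.

Step 3
Reactants: 5 [(5S)-6-iodo-5-methylhexyl]benzene; 6 but-3-en-1-ylmagnesium bromide
Product: 7 [(5S)-5-methylnon-8-en-1-yl]benzene
Conditions: Li2CuCl4 (3 mol%), THF, −20 → 23 °C
Reagents that add atoms: none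
Why: Kochi copper-catalysed sp3–sp3 coupling of a primary iodide with a primary Grignard reagent; the β-stereocentre is not involved.

Step 4
Reactants: 7 [(5S)-5-methylnon-8-en-1-yl]benzene
Product: 9 [(5S,9R)-10-iodo-5,9-dimethyldecyl]benzene, via alkylalane 8 (not isolated)
Conditions: Me3Al (2 equiv), (−)-(NMI)2ZrCl2 (3 mol%), MAO (cat.), CH2Cl2, 0 °C; evaporate; I2 (3.5 equiv), THF, 0 °C
Reagents that add atoms: trimethylaluminium C[Al](C)C; iodine II
Why: A second ZACA reaction with the enantiomeric catalyst sets C9 as (R) under pure catalyst control (the remote C5 centre has no influence), and iodinolysis gives the primary iodide.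

Step 5
Reactants: 10 3-methylcyclobutan-1-one
Product: 11 triethyl{[(3S)-3-methylcyclobut-1-en-1-yl]oxy}silane
Conditions: (R,R)-[PhCH(Me)]2NH, n-BuLi, THF, −78 °C; then 10 + Et3SiCl (in situ quench), −100 °C
Reagents that add atoms: chlorotriethylsilane CC[Si](Cl)(CC)CC
Why: Enantioselective deprotonation with a chiral lithium amide (desymmetrisation) removes one of the two enantiotopic α-protons of the prochiral ketone, which turns C3 into a stereocentre (S); the in situ silyl quench prevents self-aldol of the cyclobutanone enolate.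

Step 6
Reactants: 11 triethyl{[(3S)-3-methylcyclobut-1-en-1-yl]oxy}silane
Product: 13 (2R,3S)-3-methyl-2-[(triethylsilyl)oxy]cyclobutan-1-one, via siloxy epoxide 12 (not isolated)
Conditions: DMDO (acetone), CH2Cl2, −40 → 0 °C
Reagents that add atoms: dimethyldioxirane CC1(C)OO1
Why: Rubottom oxidation: epoxidation anti to the 3-methyl group followed by 1,4-silyl migration gives the trans α-siloxy ketone; C3 is untouched and the C2 configuration is erased later.

Step 7
Reactants: 9 [(5S,9R)-10-iodo-5,9-dimethyldecyl]benzene; 13 (2R,3S)-3-methyl-2-[(triethylsilyl)oxy]cyclobutan-1-one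
Product: 15 (1S,2R,3S)-1-[(2R,6S)-2,6-dimethyl-10-phenyldecyl]-3-methyl-2-[(triethylsilyl)oxy]cyclobutan-1-ol, via alkyllithium 14 (not isolated)
Conditions: t-BuLi (2.1 equiv), Et2O/pentane, −78 °C; then 13, −78 → 0 °C; H2O
Reagents that add atoms: none
Why: Iodine–lithium exchange followed by 1,2-addition to the strained ketone, mainly anti to the α-siloxy group; the C1 and C2 configurations (and any O-to-O silyl migration) are irrelevant because both centres become acetal carbons in step 8.

Step 8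
Reactants: 15 (1S,2R,3S)-1-[(2R,6S)-2,6-dimethyl-10-phenyldecyl]-3-methyl-2-[(triethylsilyl)oxy]cyclobutan-1-ol
Product: 18 (3R,4S,6R)-6-[(2R,6S)-2,6-dimethyl-10-phenyldecyl]-3,6-dimethoxy-4-methyl-1,2-dioxane, via hydroperoxy ketone 16 (not isolated), via peroxy-hemiketal 17 (not isolated)
Conditions: Co(acac)2 (10 mol%), O2 (1 atm), MeCN, 40 °C; Celite; then MeOH, CSA (10 mol%), 4 Å MS, 23 °C
Reagents that add atoms: dioxygen O=O; methanol CO
Why: Cobalt-catalysed aerobic oxidative ring expansion of a cyclobutanol (alkoxy radical, β-scission of C1–C2 towards the α-siloxy-stabilised radical, O2 capture, closure of the hydroperoxide on the ketone) builds the 1,2-dioxane, and acid methanolysis then equilibrates both acetal carbons to the anomerically preferred axial-OMe isomer with 4-Me and the 6-alkyl chain equatorial, so C3 and C6 of 18 are set thermodynamically relative to the untouched C4.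

Step 9
Reactants: 18 (3R,4S,6R)-6-[(2R,6S)-2,6-dimethyl-10-phenyldecyl]-3,6-dimethoxy-4-methyl-1,2-dioxane
Product: 19 (3R,4S,6R)-6-[(2R,6S)-2,6-dimethyl-10-phenyldecyl]-3-methoxy-4,6-dimethyl-1,2-dioxane
Conditions: Me3Al (3 equiv), TMSOTf (0.2 equiv), CH2Cl2, −78 → −40 °C; aq. Rochelle salt
Reagents that add atoms: trimethylaluminium C[Al](C)C
Why: Proposed new method: C-methylation of a cyclic peroxyketal through its peroxycarbenium ion – catalytic TMSOTf (then Me2AlOTf) ionises the ketone-derived C6–OMe (tertiary, far more labile than the aldehyde-derived C3–OMe), the half-chair cation keeps 4-Me pseudo-equatorial and 3-OMe pseudo-axial, and Me3Al delivers methyl along the axial trajectory anti to 3-OMe, giving axial 6-Me and equatorial 6-alkyl, i.e. (6R); the closest known reaction types are Lewis-acid substitution of peroxyketals by allylsilanes and silyl enol ethers via peroxycarbenium ions, and Me3Al C-methylation of cyclic oxocarbenium ions, including ones that carry a trioxane O–O bond, which indicates the peroxide tolerates Me3Al at low temperature.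

Step 10
Reactants: 20 trimethylsilyl acetate
Product: 21 1,1-bis[(trimethylsilyl)oxy]ethene
Conditions: LDA, THF, −78 °C; Me3SiCl, −78 → 23 °C; distil
Reagents that add atoms: chlorotrimethylsilane C[Si](C)(C)Cl
Why: Enolisation of the silyl ester and O-silylation of the enolate gives the bis-silyl ketene acetal, a neutral acetic acid enolate equivalent that is compatible with peroxides.

Step 11
Reactants: 19 (3R,4S,6R)-6-[(2R,6S)-2,6-dimethyl-10-phenyldecyl]-3-methoxy-4,6-dimethyl-1,2-dioxane; 21 1,1-bis[(trimethylsilyl)oxy]ethene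
Product: 23 2-[(3S,4S,6R)-6-[(2R,6S)-2,6-dimethyl-10-phenyldecyl]-4,6-dimethyl-1,2-dioxan-3-yl]acetic acid, via silyl ester 22 (not isolated)
Conditions: 21 (2 equiv), TMSOTf (0.5 equiv), CH2Cl2, −78 → −40 °C; pH 4 aq. buffer
Reagents that add atoms: none
Why: Lewis-acid peroxycarbenium substitution (Mukaiyama-type addition of a silyl ketene acetal): axial attack on the C3 cation in the half-chair with 4-Me pseudo-equatorial, 6-alkyl equatorial and 6-Me axial places CH2CO2 cis to 4-Me and to the 6-alkyl chain, i.e. (3S), and the silyl ester is hydrolysed on work-up.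

**Compound list**

1 | phenylmagnesium bromide | Br[Mg]c1ccccc1 | starting material
2 | 6-bromohex-1-ene | C=CCCCCBr | starting material
3 | hex-5-en-1-ylbenzene | C=CCCCCc1ccccc1 | intermediate
4 | dimethyl[(2S)-2-methyl-6-phenylhexyl]alumane | C[C@@H](CCCCc1ccccc1)C[Al](C)C | intermediate
5 | [(5S)-6-iodo-5-methylhexyl]benzene | C[C@@H](CCCCc1ccccc1)CI | intermediate
6 | but-3-en-1-ylmagnesium bromide | C=CCC[Mg]Br | starting material
7 | [(5S)-5-methylnon-8-en-1-yl]benzene | C[C@@H](CCCCc1ccccc1)CCCC=C | intermediate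
8 | dimethyl[(2R,6S)-2,6-dimethyl-10-phenyldecyl]alumane | C[C@@H](CCCCc1ccccc1)CCC[C@@H](C)C[Al](C)C | intermediate
9 | [(5S,9R)-10-iodo-5,9-dimethyldecyl]benzene | C[C@@H](CCCCc1ccccc1)CCC[C@@H](C)CI | intermediate
10 | 3-methylcyclobutan-1-one | CC1CC(=O)C1 | starting material
11 | triethyl{[(3S)-3-methylcyclobut-1-en-1-yl]oxy}silane | C[C@H]1CC(=C1)O[Si](CC)(CC)CC | intermediate
12 | triethyl{[(1R,3S,4R)-3-methyl-5-oxabicyclo[2.1.0]pentan-1-yl]oxy}silane | CC[Si](CC)(CC)O[C@]12C[C@H](C)[C@H]1O2 | intermediate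
13 | (2R,3S)-3-methyl-2-[(triethylsilyl)oxy]cyclobutan-1-one | O=C1C[C@H](C)[C@H]1O[Si](CC)(CC)CC | intermediate
14 | [(2S,6S)-2,6-dimethyl-10-phenyldecyl]lithium | C[C@@H](CCCCc1ccccc1)CCC[C@@H](C)C[Li] | intermediate
15 | (1S,2R,3S)-1-[(2R,6S)-2,6-dimethyl-10-phenyldecyl]-3-methyl-2-[(triethylsilyl)oxy]cyclobutan-1-ol | C[C@@H](CCCCc1ccccc1)CCC[C@@H](C)C[C@]1(O)C[C@H](C)[C@H]1O[Si](CC)(CC)CC | intermediate
16 | (2S,6R,10S)-1-hydroperoxy-2,6,10-trimethyl-14-phenyl-1-[(triethylsilyl)oxy]tetradecan-4-one (C1 epimers) | C[C@@H](CCCCc1ccccc1)CCC[C@@H](C)CC(=O)C[C@H](C)C(OO)O[Si](CC)(CC)CC | intermediate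
17 | (4S)-6-[(2R,6S)-2,6-dimethyl-10-phenyldecyl]-4-methyl-3-[(triethylsilyl)oxy]-1,2-dioxan-6-ol (C3 and C6 epimers) | C[C@@H](CCCCc1ccccc1)CCC[C@@H](C)CC1(O)C[C@H](C)C(O[Si](CC)(CC)CC)OO1 | intermediate
18 | (3R,4S,6R)-6-[(2R,6S)-2,6-dimethyl-10-phenyldecyl]-3,6-dimethoxy-4-methyl-1,2-dioxane | C[C@@H](CCCCc1ccccc1)CCC[C@@H](C)C[C@]1(OC)C[C@H](C)[C@H](OC)OO1 | intermediate
19 | (3R,4S,6R)-6-[(2R,6S)-2,6-dimethyl-10-phenyldecyl]-3-methoxy-4,6-dimethyl-1,2-dioxane | C[C@@H](CCCCc1ccccc1)CCC[C@@H](C)C[C@]1(C)C[C@H](C)[C@H](OC)OO1 | intermediate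
20 | trimethylsilyl acetate | CC(=O)O[Si](C)(C)C | starting material
21 | 1,1-bis[(trimethylsilyl)oxy]ethene | C=C(O[Si](C)(C)C)O[Si](C)(C)C | intermediate
22 | trimethylsilyl 2-[(3S,4S,6R)-6-[(2R,6S)-2,6-dimethyl-10-phenyldecyl]-4,6-dimethyl-1,2-dioxan-3-yl]acetate | C[C@@H](CCCCc1ccccc1)CCC[C@@H](C)C[C@]1(C)C[C@H](C)[C@H](CC(=O)O[Si](C)(C)C)OO1 | intermediate
23 | 2-[(3S,4S,6R)-6-[(2R,6S)-2,6-dimethyl-10-phenyldecyl]-4,6-dimethyl-1,2-dioxan-3-yl]acetic acid | C[C@@H](CCCCc1ccccc1)CCC[C@@H](C)C[C@]1(C)C[C@H](C)[C@H](CC(=O)O)OO1 | target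

**Step count and risks**

Total step count: 11. Longest linear sequence: 8 steps (1, 2, 3, 4, 7, 8, 9, 11).

Most likely to fail:

Step 8 (aerobic ring expansion of the α-siloxy cyclobutanol). The risk is silyl loss or over-oxidation instead of clean peroxide formation. The fallback replaces the radical ring expansion by ionic glycol cleavage and peroxide condensation. It sets out from 15: TBAF removes the silyl group to give (1S,2R,3S)-1-[(2R,6S)-2,6-dimethyl-10-phenyldecyl]-3-methylcyclobutane-1,2-diol F1. NaIO4 cleaves the glycol to (2S,6R,10S)-2,6,10-trimethyl-4-oxo-14-phenyltetradecanal F2. F2 is condensed at once with H2O2 in MeOH/CSA, the classical peroxyketalisation of a 1,4-dicarbonyl compound, and this comes back to the route at 18.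

Step 9 (the proposed C-methylation). The risks are attack of Me3Al on the O–O bond, proton loss from the cation to an enol peroxide, or poor facial selectivity. The fallback uses only known chemistry and gives up stereocontrol at C6. It sets out from 15 and passes through the diol F1 and the keto-aldehyde F2 as above. The aldehyde of F2 is protected (HC(OMe)3, MeOH, CeCl3) as (2S,6R,10S)-1,1-dimethoxy-2,6,10-trimethyl-14-phenyltetradecan-4-one F3. Wittig methylenation (Ph3P=CH2) gives [(5S,9R,13S)-14,14-dimethoxy-5,9,13-trimethyl-11-methylidenetetradecyl]benzene F4. Mukaiyama–Isayama hydroperoxysilylation (Co(acac)2, O2, Et3SiH) gives [(5S,9R,13S)-14,14-dimethoxy-5,9,11,13-tetramethyl-11-[(triethylsilyl)peroxy]tetradecyl]benzene F5 as both C11 epimers. Acid (TsOH, CH2Cl2) closes the silyl peroxide onto the acetal; the C6 epimers are separated by chromatography and the route is rejoined at 19.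

Step 11 (C3 alkylation). The reaction type is established, but the cis selectivity next to the 4-methyl group is uncertain. The fallback forms the C3–O bond last by conjugate addition instead of forming the C3–C bond on a cation. It sets out from 19: aqueous TFA/THF hydrolyses the peroxyacetal to (4S,6R)-6-[(2R,6S)-2,6-dimethyl-10-phenyldecyl]-4,6-dimethyl-1,2-dioxan-3-ol F6. Horner–Wadsworth–Emmons reaction of its ring-opened hydroperoxy aldehyde form with trimethyl phosphonoacetate (LiCl, iPr2NEt), then Et3N/CF3CH2OH, gives by intramolecular peroxide conjugate addition methyl 2-[(3S,4S,6R)-6-[(2R,6S)-2,6-dimethyl-10-phenyldecyl]-4,6-dimethyl-1,2-dioxan-3-yl]acetate F7, separated from its C3 epimer. LiOH in THF/H2O then comes back to the route at 23.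

**Further compounds**

F1 | step 8 | (1S,2R,3S)-1-[(2R,6S)-2,6-dimethyl-10-phenyldecyl]-3-methylcyclobutane-1,2-diol | C[C@@H](CCCCc1ccccc1)CCC[C@@H](C)C[C@]1(O)C[C@H](C)[C@H]1O
F2 | step 8 | (2S,6R,10S)-2,6,10-trimethyl-4-oxo-14-phenyltetradecanal | C[C@@H](CCCCc1ccccc1)CCC[C@@H](C)CC(=O)C[C@H](C)C=O
F3 | step 9 | (2S,6R,10S)-1,1-dimethoxy-2,6,10-trimethyl-14-phenyltetradecan-4-one | C[C@@H](CCCCc1ccccc1)CCC[C@@H](C)CC(=O)C[C@H](C)C(OC)OC
F4 | step 9 | [(5S,9R,13S)-14,14-dimethoxy-5,9,13-trimethyl-11-methylidenetetradecyl]benzene | C[C@@H](CCCCc1ccccc1)CCC[C@@H](C)CC(=C)C[C@H](C)C(OC)OC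
F5 | step 9 | [(5S,9R,13S)-14,14-dimethoxy-5,9,11,13-tetramethyl-11-[(triethylsilyl)peroxy]tetradecyl]benzene (C11 epimers) | C[C@@H](CCCCc1ccccc1)CCC[C@@H](C)CC(C)(OO[Si](CC)(CC)CC)C[C@H](C)C(OC)OC
F6 | step 11 | (4S,6R)-6-[(2R,6S)-2,6-dimethyl-10-phenyldecyl]-4,6-dimethyl-1,2-dioxan-3-ol (C3 epimers) | C[C@@H](CCCCc1ccccc1)CCC[C@@H](C)C[C@]1(C)C[C@H](C)C(O)OO1
F7 | step 11 | methyl 2-[(3S,4S,6R)-6-[(2R,6S)-2,6-dimethyl-10-phenyldecyl]-4,6-dimethyl-1,2-dioxan-3-yl]acetate | C[C@@H](CCCCc1ccccc1)CCC[C@@H](C)C[C@]1(C)C[C@H](C)[C@H](CC(=O)OC)OO1
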